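I start from a ratio: at equal concentrations the gas reacts with starting material 44.9 times as readily as with target, so I expect target first and over-reacted product later.

    gas phase ⇌ dissolved gas, rate k1*(csat - [dissolved gas]) (k1 = 0.515 /s, csat = 50 mM)
    target → over-reaction product (k2 = 4.83 × 10⁻⁵ /s)
    dissolved gas + target → over-reacted product (k3 = 0.0325 /M/s)
    starting material + dissolved gas → target (k4 = 1.46 /M/s)

all flasks: starting material 0.40 M; gas phase 50 mM (held)
- grey: time 6.0 min
- violet: time 20 min
- red: time 2.0 min

- at the start none of the gas is dissolved
- run time (grey): 6.0 min

1. which of the two there is more of at the end, grey (target / over-reacted product)
2. which of the two there is more of at the end, violet (target / over-reacted product)
3. which of the two there is more of at the end, red (target / over-reacted product)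
4. how much target is there at the end, in percent of the starting material charged: grey
5. how much target is there at the end, in percent of the starting material charged: violet
6. how much target is there at the end, in percent of the starting material charged: red

I turn the question round: for over-reacted product to lead at a reading, target must have fallen to about level with it, so I ask what time that takes. I write the balance of the gas, since [dissolved gas] can reach 50 mM while the charge of starting material is 0.40 M. The change in [dissolved gas] is the supply through the surface, proportional to the gap below saturation, minus what starting material and target take. The supply is at most 25.8 mM/s. Integrating the balance, each mole of gas used costs the liquid some time at saturation, so converting the charge costs a dead time of 15.5 s.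

Beyond the dead time, the drain by target stays small against the transfer, so I take [dissolved gas] as 50 mM. Target then decays in a pseudo-first-order way, and nearly all of the loss goes to over-reacted product. The time constant is 9.96 min, and this life of target under saturated gas is the quantity I carry. It is long against the dead time.

My rule, which treats the whole charge as turned into target at the dead time, is that the target share equals the exponential of minus the time past the dead time, divided by the life. By this estimate the two products stand level at the dead time plus ln(2) lives, which I reckon as 7.16 min. Grey stops earlier than this reckoned time, as red does, while violet stops later. So I commit to target in grey, over-reacted product in violet and target in red. The target shares I reckon are 56.2% for grey, 13.8% for violet and 84.0% for red.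

The forecast gives 58% for grey, 14.5% for violet and 86% for red, with the decay of target going “almost all to over-reacted product”.

The flask gives 58.3% target in grey, 14.4% in violet and 86.4% in red. The lead goes to target in grey, to over-reacted product in violet and to target in red. In grey, [dissolved gas] stands at 0.0493 M at 6.00 min, against a saturation of 50 mM. I use the life once more on red read later, at 5.0 min, which is earlier than my reckoned level time. The rule gives 62.1% target, and that flask holds 64.3% target against 34.6% over-reacted product.

(The constants used here are made up.)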